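## The problem

- The target is a stilbene trimer built on a 2,3-dihydro-1H-indene: five-membered ring C fused to the 4,6-dihydroxybenzo ring B, with a 4-hydroxyphenyl group (ring A) on C3 and a 3,5-dihydroxyphenyl group (ring D) on C2. C1 carries an exocyclic methine C8 that is bonded to C5′ of a trans-2′,3′-diaryl-2′,3′-dihydrobenzofuran (benzo ring E, furan ring F, aryl rings G on C3′ and H on C2′).
- The C1=C8 bond is Z: ring E is cis to C7a and faces H7. This is the more crowded and presumably less stable geometry, so an olefination or any acid-equilibrated route is expected to favour the wrong isomer.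
- There are two trans stereodiads, C2/C3 (R,R) and C2′/C3′ (S,S). Within a diad one centre can control the other, because trans is the thermodynamic arrangement. The diads are separated by ring E and the alkene, so neither can control the other.
- C2 is benzylic and allylic. Strong base threatens epimerisation or migration of the double bond into ring C. Protonation at C1 gives a C8 cation stabilised by the ring E oxygen, which would scramble the alkene geometry.
- Eight free phenols, an electron-rich styrene and the acid-labile benzylic C2′–O1′ bond exclude oxidants, strong protic acid and hydrogenation late in the route.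
- The enabling feature: across C1=C8 the ring B carbon C7a (on C1) and the ring E carbon C5′ (on C8) are cis, and C8 carries only hydrogen besides. This is the pattern left when an aryl–palladium at C7a adds syn across a terminal alkyne C1≡C8 and the alkenyl–palladium is then arylated. C7a is an oxygen-free benzene carbon meta to both ring B oxygens, so it can carry a bromide from the first starting material.

## Retrosynthesis

**26 to 25.** The eight O–H bonds are traced back to benzyl ethers in 25. Methyl ethers would need a boron tribromide treatment at room temperature that endangers the Z alkene and ring F, and aryl silyl ethers would not survive the carbonate/methanol and aqueous-base steps. Benzyl ethers can be removed at −78 °C without a proton source and without hydrogen. The forward step must leave C1=C8 and C2′–O1′ untouched.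

**25 to 13 and 24 (key cut).** Two bonds are cut, C7a–C1 (ring C) and C8–C5′. Cutting C1=C8 instead (olefination of an indanone) leaves the geometry to thermodynamics. Cutting only C8–C5′ needs a stereodefined alkenyl metal on a finished indane. The double cut gives the acyclic bromo-alkyne 13 and the boronate 24, each about half the target and each carrying one diad. The forward reaction must insert the alkyne before cross-coupling and must deliver ring E cis to C7a; syn carbopalladation does both. The remote stereo-relation is solved by convergence of two enantioenriched halves.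

**13 to 12 to 10.** The C1≡C8 triple bond is cut back to a carbonyl at C1 (one-carbon homologation), and the ring B ether at C4 to the phenol 12. The C4 oxygen is ortho to C3a, so C1 and O4 can be tied into a six-membered lactone, the trans-3,4-diaryl-dihydrocoumarin 10. This converts an acyclic 1,2-diaryl diad into a cyclic one in which C2 (alpha to the carbonyl) can be equilibrated to trans. The forward steps must reduce and homologate without losing C2.

**10 to 6 and 7.** C2–C3 and O4–C1 are cut: a formal [4+2] union of the ortho-quinone methide 9 (released from sulfone 6) with the enolate of arylacetic acid 7 (activated as 8). This uses the same polarity as the biosynthetic quinone methides, with C3 electrophilic. Conjugate arylation of a preformed coumarin would instead need an alpha-arylation in the presence of the aryl bromide. Only the face of attack at C3 needs catalyst control; C2 follows by equilibration.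

**6 to 5 to 3 and 4, then 3 to 2 to 1.** The C3–ring A bond comes from addition of Grignard reagent 4 to salicylaldehyde 3. The formyl carbon comes from formylation of 1 and the single benzyl ether from regioselective alkylation of 2. Bromine cannot be introduced later by electrophilic substitution because C7a is meta to both oxygens, so it comes with 1.

**24 to 23 to 22 to 20 to 16 and 17, then 16 to 14 and 15.** C5′–B comes from C5′–Br. The C2′–C3′ bond of ring F is cut to a diaryl carbene inserting into the benzylic ether C–H bond of hydrazone 20. The catalyst sets C3′, and C2′ is corrected from cis (22) to trans (23) by reversible ionisation of C2′–O1′. Oxidative phenol–stilbene coupling would build the same ring in one step but only as a racemate. Hydrazone 20 comes from nitrile 16 and the Grignard reagent of 17, and 16 from phenol 14 and chloride 15.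

## Roads not taken

**Alternative 1:** (the most obvious) biomimetic oxidative coupling.
- Cut: O1′–C2′ and C3′–C3a′. Ring F is formed last by oxidative [3+2] coupling of the ring E phenol of the Z dimer A1 with the stilbene A2.
- Why not: it is short, but nothing in A1 can transmit configuration over the seven bonds to C2′/C3′, so the target and its diastereomer A3 must form together. A1 itself would arise from radical dimerisation as a racemate, with its E isomer. Four different phenol types compete for the oxidant. The chosen plan sets each diad under its own absolute control and fixes the geometry stereospecifically.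

**Alternative 2:** indanone olefination.
- Cut: C1=C8. Ketone A4 would be olefinated with the ylide from phosphonium salt A5.
- Why not: A4 is hindered and enolisable at C2. The ylide is semi-stabilised, and the less crowded E isomer A6 should dominate over 25. Ring C and the fragment union would need separate steps, whereas the chosen step does both and fixes Z by mechanism.

**Alternative 3:** internal alkyne with hydride capture.
- Cut: C7a–C1 only. Sonogashira coupling of 13 with a ring E halide gives the diarylalkyne A7, followed by reductive 5-exo-dig cyclisation.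
- Why not: syn addition of aryl and hydride puts hydrogen cis to C7a and ring E cis to C2, which is the E isomer A6. The step count is the same but the geometry is wrong. This is why the alkyne must be terminal and the capture must be by the aryl group.

Key step: step 13

Assumption: the enantiomer of HyperBTM that gives lactone 10 is used in step 5; the sense of induction of Rh2(S-PTAD)4 (step 10) is taken by analogy with related substrates, the catalyst enantiomer meant being the one that gives the configuration written; 4, 7, 15 and 17 are taken as catalogue compounds.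

## Steps

Step 1
Reactants: 1 5-bromobenzene-1,3-diol
Product: 2 2-bromo-4,6-dihydroxybenzaldehyde
Conditions: POCl3, DMF, MeCN, 0 °C to rt; then H2O, 50 °C
Reagents that add atoms: N,N-dimethylformamide CN(C)C=O; water O
Why: Vilsmeier–Haack formylation of a resorcinol goes ortho to one hydroxyl and para to the other, not between the oxygens, so the formyl group lands on the ring carbon (future C3a) flanked by bromine (future C7a) and hydroxyl (future O4).

Step 2
Reactants: 2 2-bromo-4,6-dihydroxybenzaldehyde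
Product: 3 4-(benzyloxy)-2-bromo-6-hydroxybenzaldehyde
Conditions: BnBr (1.05 equiv), NaHCO3, MeCN, 70 °C
Reagents that add atoms: benzyl bromide BrCc1ccccc1
Why: Regioselective Williamson etherification; the 6-hydroxyl is hydrogen-bonded to the aldehyde and is not alkylated by a weak base, so only the para hydroxyl reacts.

Step 3
Reactants: 3 4-(benzyloxy)-2-bromo-6-hydroxybenzaldehyde; 4 4-(benzyloxy)phenylmagnesium bromide
Product: 5 rac-5-(benzyloxy)-2-{[4-(benzyloxy)phenyl](hydroxy)methyl}-3-bromophenol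
Conditions: 4 (2.3 equiv), THF, 0 °C to rt; aq. NH4Cl
Reagents that add atoms: none
Why: Grignard addition to the aldehyde after the first equivalent has formed the magnesium phenoxide; the carbinol centre need not be controlled because it is planarised in step 5.

Step 4
Reactants: 5 rac-5-(benzyloxy)-2-{[4-(benzyloxy)phenyl](hydroxy)methyl}-3-bromophenol
Product: 6 rac-5-(benzyloxy)-2-{[4-(benzyloxy)phenyl](4-methylbenzenesulfonyl)methyl}-3-bromophenol
Conditions: 4-MeC6H4SO2H, CH2Cl2, rt
Reagents that add atoms: 4-methylbenzenesulfinic acid Cc1ccc(cc1)S(O)=O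
Why: Acid-promoted ionisation of the doubly activated benzhydrol and S-alkylation of the sulfinate gives a storable precursor that releases the ortho-quinone methide under mild base.

Step 5
Reactants: 6 rac-5-(benzyloxy)-2-{[4-(benzyloxy)phenyl](4-methylbenzenesulfonyl)methyl}-3-bromophenol; 7 [3,5-bis(benzyloxy)phenyl]acetic acid
Product: 10 (3R,4R)-7-(benzyloxy)-4-[4-(benzyloxy)phenyl]-3-[3,5-bis(benzyloxy)phenyl]-5-bromo-3,4-dihydro-2H-1-benzopyran-2-one, via mixed pivalic anhydride 8 (not isolated), via ortho-quinone methide 9 (not isolated)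
Conditions: 7, t-BuCOCl, i-Pr2NEt, CH2Cl2, 0 °C; then 6, HyperBTM (10 mol %, whichever enantiomer leads to the 3R,4R lactone), Cs2CO3, −20 °C to rt; then DBU (20 mol %), rt
Reagents that add atoms: none
Why: Isothiourea-catalysed Michael addition–lactonisation: the catalyst-bound C1-ammonium enolate from 8 adds to the methide carbon of 9 on the face set by the catalyst (future C3) and the phenoxide closes the lactone and releases the catalyst; DBU then equilibrates the alpha centre (future C2) to the trans lactone, in which the two aryl groups avoid a gauche contact, so the stereoconvergent sequence needs catalyst control at one centre only.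

Step 6
Reactants: 10 (3R,4R)-7-(benzyloxy)-4-[4-(benzyloxy)phenyl]-3-[3,5-bis(benzyloxy)phenyl]-5-bromo-3,4-dihydro-2H-1-benzopyran-2-one
Product: 12 5-(benzyloxy)-2-{(1R,2S)-1-[4-(benzyloxy)phenyl]-2-[3,5-bis(benzyloxy)phenyl]but-3-yn-1-yl}-3-bromophenol, via lactol 11 (not isolated)
Conditions: i-Bu2AlH (1.1 equiv), CH2Cl2, −78 °C; then MeOH, K2CO3, dimethyl (1-diazo-2-oxopropyl)phosphonate, −78 °C to rt
Reagents that add atoms: dimethyl (1-diazo-2-oxopropyl)phosphonate CC(=O)C(=[N+]=[N-])P(=O)(OC)OC
Why: Half-reduction of the aryl lactone and Ohira–Bestmann homologation of the ring-opened aldehyde turn the lactone carbonyl into C1≡C8 and free the C4 phenol; the aldehyde is held mostly as the lactol and its alpha hydrogen is flanked by an aryl and a diarylmethyl group, which should keep enolisation slower than homologation (the descriptor at C2 changes from R to S only because the priorities change).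

Step 7
Reactants: 12 5-(benzyloxy)-2-{(1R,2S)-1-[4-(benzyloxy)phenyl]-2-[3,5-bis(benzyloxy)phenyl]but-3-yn-1-yl}-3-bromophenol
Product: 13 1,5-bis(benzyloxy)-2-{(1R,2S)-1-[4-(benzyloxy)phenyl]-2-[3,5-bis(benzyloxy)phenyl]but-3-yn-1-yl}-3-bromobenzene
Conditions: BnBr, K2CO3, DMF, rt
Reagents that add atoms: benzyl bromide BrCc1ccccc1
Why: Williamson etherification; it blocks the phenol, which could otherwise add to the alkyne in a 6-exo-dig sense under palladium and base in step 13.

Step 8
Reactants: 14 5-bromo-2-hydroxybenzonitrile; 15 1-(benzyloxy)-4-(chloromethyl)benzene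
Product: 16 2-{[4-(benzyloxy)phenyl]methoxy}-5-bromobenzonitrile
Conditions: K2CO3, DMF, 60 °C
Reagents that add atoms: none
Why: Williamson etherification of an acidic cyanophenol with an activated benzylic chloride; the new O–CH2 group carries the C–H bonds used in step 10.

Step 9
Reactants: 16 2-{[4-(benzyloxy)phenyl]methoxy}-5-bromobenzonitrile; 17 1,3-bis(benzyloxy)-5-bromobenzene
Product: 20 (2-{[4-(benzyloxy)phenyl]methoxy}-5-bromophenyl)[3,5-bis(benzyloxy)phenyl]methanone hydrazone, via arylmagnesium bromide 18 (not isolated), via N-unsubstituted ketimine 19 (not isolated)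
Conditions: 17, Mg, THF, reflux; then 16, THF, 0 to 50 °C; MeOH; then N2H4·H2O, AcOH (cat.), EtOH, 70 °C
Reagents that add atoms: hydrazine NN
Why: Grignard addition to the nitrile stops at the imine, and transimination of the N–H ketimine with hydrazine gives the hydrazone without a separate ketone stage; the aryl bromide of 16 is inert to the arylmagnesium reagent.

Step 10
Reactants: 20 (2-{[4-(benzyloxy)phenyl]methoxy}-5-bromophenyl)[3,5-bis(benzyloxy)phenyl]methanone hydrazone
Product: 22 (2R,3S)-2-[4-(benzyloxy)phenyl]-3-[3,5-bis(benzyloxy)phenyl]-5-bromo-2,3-dihydro-1-benzofuran, via diaryldiazomethane 21 (not isolated)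
Conditions: MnO2, Rh2(S-PTAD)4 (1 mol %), CH2Cl2, 0 °C
Reagents that add atoms: none
Why: Oxidation to the diazo compound and dirhodium-catalysed intramolecular C–H insertion of the donor/donor carbene into the activated benzylic ether C–H bond closes ring F; the chiral carboxylate catalyst sets C3′ (S) and the concerted insertion gives the cis isomer kinetically.

Step 11
Reactants: 22 (2R,3S)-2-[4-(benzyloxy)phenyl]-3-[3,5-bis(benzyloxy)phenyl]-5-bromo-2,3-dihydro-1-benzofuran
Product: 23 (2S,3S)-2-[4-(benzyloxy)phenyl]-3-[3,5-bis(benzyloxy)phenyl]-5-bromo-2,3-dihydro-1-benzofuran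
Conditions: CF3CO2H, CH2Cl2, 0 °C to rt
Reagents that add atoms: none
Why: Reversible acid ionisation of the C2′–O1′ bond (a 4-alkoxybenzylic cation) and reclosure epimerise C2′ only, funnelling the cis isomer to the thermodynamic trans one while C3′ keeps the configuration set in step 10.

Step 12
Reactants: 23 (2S,3S)-2-[4-(benzyloxy)phenyl]-3-[3,5-bis(benzyloxy)phenyl]-5-bromo-2,3-dihydro-1-benzofuran
Product: 24 2-{(2S,3S)-2-[4-(benzyloxy)phenyl]-3-[3,5-bis(benzyloxy)phenyl]-2,3-dihydro-1-benzofuran-5-yl}-4,4,5,5-tetramethyl-1,3,2-dioxaborolane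
Conditions: B2pin2, Pd(dppf)Cl2 (3 mol %), KOAc, 1,4-dioxane, 85 °C
Reagents that add atoms: bis(pinacolato)diboron CC1(C)OB(OC1(C)C)B1OC(C)(C)C(C)(C)O1
Why: Miyaura borylation of an aryl bromide; the stereocentres are remote from the reacting carbon and not acidic.

Step 13
Reactants: 13 1,5-bis(benzyloxy)-2-{(1R,2S)-1-[4-(benzyloxy)phenyl]-2-[3,5-bis(benzyloxy)phenyl]but-3-yn-1-yl}-3-bromobenzene; 24 2-{(2S,3S)-2-[4-(benzyloxy)phenyl]-3-[3,5-bis(benzyloxy)phenyl]-2,3-dihydro-1-benzofuran-5-yl}-4,4,5,5-tetramethyl-1,3,2-dioxaborolane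
Product: 25 (1Z,2R,3R)-4,6-bis(benzyloxy)-3-[4-(benzyloxy)phenyl]-2-[3,5-bis(benzyloxy)phenyl]-1-({(2S,3S)-2-[4-(benzyloxy)phenyl]-3-[3,5-bis(benzyloxy)phenyl]-2,3-dihydro-1-benzofuran-5-yl}methylidene)-2,3-dihydro-1H-indene
Conditions: Pd(OAc)2 (5 mol %), SPhos (10 mol %), K3PO4, toluene/H2O (10:1), 70 °C, 24 added slowly
Reagents that add atoms: none
Why: Zerovalent palladium inserts into the C7a–Br bond of 13, the aryl–palladium adds syn across the tethered terminal alkyne to form C7a–C1, and the alkenyl–palladium (metal on C8, cis to C7a) is captured by transmetalation with 24 and reductive elimination with retention. The closest known reaction type is the palladium-catalysed cyclisation–anion capture cascade, an intramolecular alkyne carbopalladation terminated by Suzuki–Miyaura coupling. Ring C is the only ring closed and it closes 5-exo-dig; a syn addition in the endo sense would put an E double bond into a six-membered ring. No stereocentre is created: C2 and C3 pass through unchanged because the alkenyl–palladium has no beta hydrogen and phosphate is too weak a base to isomerise the propargylic position. The new stereo-element is the C1=C8 geometry, fixed as Z by the syn insertion and the retentive coupling, not by product stability. The step needs insertion to precede cross-coupling, which the substrate secures by offering a unimolecular five-ring closure against a bimolecular transmetalation kept slow by adding 24 gradually. The union of two enantioenriched halves also settles the relation between the two remote diads.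

Step 14
Reactants: 25 (1Z,2R,3R)-4,6-bis(benzyloxy)-3-[4-(benzyloxy)phenyl]-2-[3,5-bis(benzyloxy)phenyl]-1-({(2S,3S)-2-[4-(benzyloxy)phenyl]-3-[3,5-bis(benzyloxy)phenyl]-2,3-dihydro-1-benzofuran-5-yl}methylidene)-2,3-dihydro-1H-indene
Product: 26 (1Z,2R,3R)-2-(3,5-dihydroxyphenyl)-1-{[(2S,3S)-3-(3,5-dihydroxyphenyl)-2-(4-hydroxyphenyl)-2,3-dihydro-1-benzofuran-5-yl]methylidene}-3-(4-hydroxyphenyl)-2,3-dihydro-1H-indene-4,6-diol
Conditions: BCl3, C6HMe5, CH2Cl2, −78 °C; then MeOH, −78 °C to rt
Reagents that add atoms: none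
Why: Lewis acid cleavage of aryl benzyl ethers with pentamethylbenzene as a non-basic benzyl cation scavenger works at −78 °C without a proton source or hydrogen, so the Z alkene, C2 and ring F should survive and the electron-rich rings are not C-benzylated.

## Compound list

1 | 5-bromobenzene-1,3-diol | Oc1cc(O)cc(Br)c1 | starting material
2 | 2-bromo-4,6-dihydroxybenzaldehyde | O=Cc1c(Br)cc(O)cc1O | intermediate
3 | 4-(benzyloxy)-2-bromo-6-hydroxybenzaldehyde | O=Cc1c(Br)cc(OCc2ccccc2)cc1O | intermediate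
4 | 4-(benzyloxy)phenylmagnesium bromide | Br[Mg]c1ccc(OCc2ccccc2)cc1 | starting material
5 | rac-5-(benzyloxy)-2-{[4-(benzyloxy)phenyl](hydroxy)methyl}-3-bromophenol (racemic) | OC(c1ccc(OCc2ccccc2)cc1)c1c(Br)cc(OCc2ccccc2)cc1O | intermediate
6 | rac-5-(benzyloxy)-2-{[4-(benzyloxy)phenyl](4-methylbenzenesulfonyl)methyl}-3-bromophenol (racemic) | Cc1ccc(cc1)S(=O)(=O)C(c1ccc(OCc2ccccc2)cc1)c1c(Br)cc(OCc2ccccc2)cc1O | intermediate
7 | [3,5-bis(benzyloxy)phenyl]acetic acid | OC(=O)Cc1cc(OCc2ccccc2)cc(OCc2ccccc2)c1 | starting material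
8 | [3,5-bis(benzyloxy)phenyl]acetic 2,2-dimethylpropanoic anhydride | CC(C)(C)C(=O)OC(=O)Cc1cc(OCc2ccccc2)cc(OCc2ccccc2)c1 | intermediate (not isolated)
9 | 3-(benzyloxy)-6-{[4-(benzyloxy)phenyl]methylidene}-5-bromocyclohexa-2,4-dien-1-one (alkene geometry not defined) | O=C1C=C(OCc2ccccc2)C=C(Br)C1=Cc1ccc(OCc2ccccc2)cc1 | intermediate (not isolated)
10 | (3R,4R)-7-(benzyloxy)-4-[4-(benzyloxy)phenyl]-3-[3,5-bis(benzyloxy)phenyl]-5-bromo-3,4-dihydro-2H-1-benzopyran-2-one | c5ccccc5COc1ccc([C@H]2[C@H](c3cc(OCc5ccccc5)cc(OCc5ccccc5)c3)C(=O)Oc3cc(OCc5ccccc5)cc(Br)c32)cc1 | intermediate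
11 | (3R,4R)-7-(benzyloxy)-4-[4-(benzyloxy)phenyl]-3-[3,5-bis(benzyloxy)phenyl]-5-bromo-3,4-dihydro-2H-1-benzopyran-2-ol (anomeric mixture) | c5ccccc5COc1ccc([C@H]2[C@H](c3cc(OCc5ccccc5)cc(OCc5ccccc5)c3)C(O)Oc3cc(OCc5ccccc5)cc(Br)c32)cc1 | intermediate (not isolated)
12 | 5-(benzyloxy)-2-{(1R,2S)-1-[4-(benzyloxy)phenyl]-2-[3,5-bis(benzyloxy)phenyl]but-3-yn-1-yl}-3-bromophenol | c5ccccc5COc1ccc([C@@H]([C@@H](C#C)c2cc(OCc5ccccc5)cc(OCc5ccccc5)c2)c2c(O)cc(OCc5ccccc5)cc2Br)cc1 | intermediate
13 | 1,5-bis(benzyloxy)-2-{(1R,2S)-1-[4-(benzyloxy)phenyl]-2-[3,5-bis(benzyloxy)phenyl]but-3-yn-1-yl}-3-bromobenzene | c5ccccc5COc1ccc([C@@H]([C@@H](C#C)c2cc(OCc5ccccc5)cc(OCc5ccccc5)c2)c2c(OCc5ccccc5)cc(OCc5ccccc5)cc2Br)cc1 | intermediate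
14 | 5-bromo-2-hydroxybenzonitrile | N#Cc1cc(Br)ccc1O | starting material
15 | 1-(benzyloxy)-4-(chloromethyl)benzene | ClCc1ccc(OCc2ccccc2)cc1 | starting material
16 | 2-{[4-(benzyloxy)phenyl]methoxy}-5-bromobenzonitrile | N#Cc1cc(Br)ccc1OCc1ccc(OCc2ccccc2)cc1 | intermediate
17 | 1,3-bis(benzyloxy)-5-bromobenzene | Brc1cc(OCc2ccccc2)cc(OCc2ccccc2)c1 | starting material
18 | 3,5-bis(benzyloxy)phenylmagnesium bromide | Br[Mg]c1cc(OCc2ccccc2)cc(OCc2ccccc2)c1 | intermediate (not isolated)
19 | 1-(2-{[4-(benzyloxy)phenyl]methoxy}-5-bromophenyl)-1-[3,5-bis(benzyloxy)phenyl]methanimine | N=C(c1cc(Br)ccc1OCc1ccc(OCc2ccccc2)cc1)c1cc(OCc2ccccc2)cc(OCc2ccccc2)c1 | intermediate (not isolated)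
20 | (2-{[4-(benzyloxy)phenyl]methoxy}-5-bromophenyl)[3,5-bis(benzyloxy)phenyl]methanone hydrazone (C=N geometry not defined) | NN=C(c1cc(Br)ccc1OCc1ccc(OCc2ccccc2)cc1)c1cc(OCc2ccccc2)cc(OCc2ccccc2)c1 | intermediate
21 | 1-{[4-(benzyloxy)phenyl]methoxy}-2-{[3,5-bis(benzyloxy)phenyl](diazo)methyl}-4-bromobenzene | [N-]=[N+]=C(c1cc(Br)ccc1OCc1ccc(OCc2ccccc2)cc1)c1cc(OCc2ccccc2)cc(OCc2ccccc2)c1 | intermediate (not isolated)
22 | (2R,3S)-2-[4-(benzyloxy)phenyl]-3-[3,5-bis(benzyloxy)phenyl]-5-bromo-2,3-dihydro-1-benzofuran (cis) | Brc1ccc2c(c1)[C@H](c1cc(OCc3ccccc3)cc(OCc3ccccc3)c1)[C@H](c1ccc(OCc3ccccc3)cc1)O2 | intermediate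
23 | (2S,3S)-2-[4-(benzyloxy)phenyl]-3-[3,5-bis(benzyloxy)phenyl]-5-bromo-2,3-dihydro-1-benzofuran (trans) | Brc1ccc2c(c1)[C@H](c1cc(OCc3ccccc3)cc(OCc3ccccc3)c1)[C@@H](c1ccc(OCc3ccccc3)cc1)O2 | intermediate
24 | 2-{(2S,3S)-2-[4-(benzyloxy)phenyl]-3-[3,5-bis(benzyloxy)phenyl]-2,3-dihydro-1-benzofuran-5-yl}-4,4,5,5-tetramethyl-1,3,2-dioxaborolane | CC1(C)OB(OC1(C)C)c1ccc2c(c1)[C@H](c1cc(OCc3ccccc3)cc(OCc3ccccc3)c1)[C@@H](c1ccc(OCc3ccccc3)cc1)O2 | intermediate
25 | (1Z,2R,3R)-4,6-bis(benzyloxy)-3-[4-(benzyloxy)phenyl]-2-[3,5-bis(benzyloxy)phenyl]-1-({(2S,3S)-2-[4-(benzyloxy)phenyl]-3-[3,5-bis(benzyloxy)phenyl]-2,3-dihydro-1-benzofuran-5-yl}methylidene)-2,3-dihydro-1H-indene | c5ccccc5COc1ccc([C@@H]2c3c(OCc5ccccc5)cc(OCc5ccccc5)cc3/C(=C\c3ccc4c(c3)[C@H](c3cc(OCc5ccccc5)cc(OCc5ccccc5)c3)[C@@H](c3ccc(OCc5ccccc5)cc3)O4)[C@H]2c2cc(OCc5ccccc5)cc(OCc5ccccc5)c2)cc1 | intermediate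
26 | (1Z,2R,3R)-2-(3,5-dihydroxyphenyl)-1-{[(2S,3S)-3-(3,5-dihydroxyphenyl)-2-(4-hydroxyphenyl)-2,3-dihydro-1-benzofuran-5-yl]methylidene}-3-(4-hydroxyphenyl)-2,3-dihydro-1H-indene-4,6-diol | Oc1ccc([C@@H]2c3c(O)cc(O)cc3/C(=C\c3ccc4c(c3)[C@H](c3cc(O)cc(O)c3)[C@@H](c3ccc(O)cc3)O4)[C@H]2c2cc(O)cc(O)c2)cc1 | target

## Step count and risk

Total: 14 steps. Longest linear sequence: 9 steps (steps 1 to 7, 13, 14). The second branch has 5 steps (8 to 12) before the union.

**Step 13 (key step).**
- What may go wrong: cross-coupling of the aryl–palladium with 24 before the alkyne has inserted; base-mediated palladation and oligomerisation of the terminal alkyne; a 1,4-shift of palladium from C8 to C7 before capture. The cause is that a fast, ligand-accelerated transmetalation competes with the insertion.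
- Fallback: separate ring closure from union. Setting out from 13, the same carbopalladation is terminated with bis(pinacolato)diboron (Pd(OAc)2, PPh3, KOAc, toluene, 80 °C), where no activated boronate is present. This should give the alkenylboronate 2-{(Z)-[(2R,3R)-4,6-bis(benzyloxy)-3-[4-(benzyloxy)phenyl]-2-[3,5-bis(benzyloxy)phenyl]-2,3-dihydro-1H-inden-1-ylidene]methyl}-4,4,5,5-tetramethyl-1,3,2-dioxaborolane F1. F1 is then coupled with bromide 23 under Suzuki–Miyaura conditions (Pd(dppf)Cl2, K3PO4, dioxane/H2O) and returns to the route at 25.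

**Step 5.**
- What may go wrong: poor facial selectivity at the methide carbon, because the bromine next to it twists the quinone methide; incomplete equilibration to the trans lactone.
- Fallback: replace catalyst control by auxiliary control. Setting out from 7, anhydride 8 acylates lithiated (S)-4-benzyl-1,3-oxazolidin-2-one to give (4S)-4-benzyl-3-{[3,5-bis(benzyloxy)phenyl]acetyl}-1,3-oxazolidin-2-one F2. Its sodium enolate (NaN(SiMe3)2, THF, −78 °C) adds to 9 released from 6 by a second equivalent of base. The phenoxide lactonises with expulsion of the auxiliary, and DBU equilibration returns to the route at 10.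

**Step 6.**
- What may go wrong: enolisation of the ring-opened alpha-aryl aldehyde under carbonate/methanol with loss of configuration at C2; over-reduction of the reactive aryl lactone.
- Fallback: homologate under non-basic Wittig-type conditions. Setting out from 11 (isolated after the i-Bu2AlH reduction of 10), Ramirez olefination (CBr4, PPh3, Zn, CH2Cl2) gives 5-(benzyloxy)-2-{(1R,2S)-1-[4-(benzyloxy)phenyl]-2-[3,5-bis(benzyloxy)phenyl]-4,4-dibromobut-3-en-1-yl}-3-bromophenol F3. Benzylation (BnBr, K2CO3, DMF) gives 1,5-bis(benzyloxy)-2-{(1R,2S)-1-[4-(benzyloxy)phenyl]-2-[3,5-bis(benzyloxy)phenyl]-4,4-dibromobut-3-en-1-yl}-3-bromobenzene F4. Dehydrobromination with NaN(SiMe3)2 (THF, −78 °C) gives the bromoalkyne 1,5-bis(benzyloxy)-2-{(1R,2R)-1-[4-(benzyloxy)phenyl]-2-[3,5-bis(benzyloxy)phenyl]-4-bromobut-3-yn-1-yl}-3-bromobenzene F5. Its alkynyl bromide is exchanged selectively with i-PrMgCl at −78 °C and protonated, returning to the route at 13.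

**Step 10.**
- What may go wrong: insufficient enantioselectivity in the insertion, or azine formation from the diazo compound outrunning carbene transfer.
- Fallback: resolution. Setting out from 20, MnO2 with Rh2(OAc)4 gives the racemic cis bromide rac-(2R,3S)-2-[4-(benzyloxy)phenyl]-3-[3,5-bis(benzyloxy)phenyl]-5-bromo-2,3-dihydro-1-benzofuran F6. CF3CO2H gives the racemic trans bromide rac-(2S,3S)-2-[4-(benzyloxy)phenyl]-3-[3,5-bis(benzyloxy)phenyl]-5-bromo-2,3-dihydro-1-benzofuran F7. Preparative chromatography on a chiral stationary phase returns to the route at 23.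

**Step 14.**
- What may go wrong: Lewis or adventitious protic acid isomerises C1=C8 from Z to E through the C8 cation stabilised by ring E, or opens ring F at C2′–O1′.
- Fallback: restore the geometry photochemically. Setting out from 25, the deprotection is run as above; any (1E,2R,3R)-2-(3,5-dihydroxyphenyl)-1-{[(2S,3S)-3-(3,5-dihydroxyphenyl)-2-(4-hydroxyphenyl)-2,3-dihydro-1-benzofuran-5-yl]methylidene}-3-(4-hydroxyphenyl)-2,3-dihydro-1H-indene-4,6-diol F8 that forms is irradiated at 365 nm in degassed methanol. The stilbene-type E-to-Z photoisomerisation should lead to a Z-rich photostationary state, and separation returns to the route at 26.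

## Further compounds

F1 | step 13 | 2-{(Z)-[(2R,3R)-4,6-bis(benzyloxy)-3-[4-(benzyloxy)phenyl]-2-[3,5-bis(benzyloxy)phenyl]-2,3-dihydro-1H-inden-1-ylidene]methyl}-4,4,5,5-tetramethyl-1,3,2-dioxaborolane | c5ccccc5COc1ccc([C@@H]2c3c(OCc5ccccc5)cc(OCc5ccccc5)cc3/C(=C\B3OC(C)(C)C(C)(C)O3)[C@H]2c2cc(OCc5ccccc5)cc(OCc5ccccc5)c2)cc1
F2 | step 5 | (4S)-4-benzyl-3-{[3,5-bis(benzyloxy)phenyl]acetyl}-1,3-oxazolidin-2-one | O=C1OC[C@H](Cc2ccccc2)N1C(=O)Cc1cc(OCc2ccccc2)cc(OCc2ccccc2)c1
F3 | step 6 | 5-(benzyloxy)-2-{(1R,2S)-1-[4-(benzyloxy)phenyl]-2-[3,5-bis(benzyloxy)phenyl]-4,4-dibromobut-3-en-1-yl}-3-bromophenol | c5ccccc5COc1ccc([C@@H]([C@@H](C=C(Br)Br)c2cc(OCc5ccccc5)cc(OCc5ccccc5)c2)c2c(O)cc(OCc5ccccc5)cc2Br)cc1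
F4 | step 6 | 1,5-bis(benzyloxy)-2-{(1R,2S)-1-[4-(benzyloxy)phenyl]-2-[3,5-bis(benzyloxy)phenyl]-4,4-dibromobut-3-en-1-yl}-3-bromobenzene | c5ccccc5COc1ccc([C@@H]([C@@H](C=C(Br)Br)c2cc(OCc5ccccc5)cc(OCc5ccccc5)c2)c2c(OCc5ccccc5)cc(OCc5ccccc5)cc2Br)cc1
F5 | step 6 | 1,5-bis(benzyloxy)-2-{(1R,2R)-1-[4-(benzyloxy)phenyl]-2-[3,5-bis(benzyloxy)phenyl]-4-bromobut-3-yn-1-yl}-3-bromobenzene | c5ccccc5COc1ccc([C@@H]([C@@H](C#CBr)c2cc(OCc5ccccc5)cc(OCc5ccccc5)c2)c2c(OCc5ccccc5)cc(OCc5ccccc5)cc2Br)cc1
F6 | step 10 | rac-(2R,3S)-2-[4-(benzyloxy)phenyl]-3-[3,5-bis(benzyloxy)phenyl]-5-bromo-2,3-dihydro-1-benzofuran (racemic cis, both enantiomers written) | Brc1ccc2c(c1)[C@H](c1cc(OCc3ccccc3)cc(OCc3ccccc3)c1)[C@H](c1ccc(OCc3ccccc3)cc1)O2.Brc1ccc2c(c1)[C@@H](c1cc(OCc3ccccc3)cc(OCc3ccccc3)c1)[C@@H](c1ccc(OCc3ccccc3)cc1)O2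
F7 | step 10 | rac-(2S,3S)-2-[4-(benzyloxy)phenyl]-3-[3,5-bis(benzyloxy)phenyl]-5-bromo-2,3-dihydro-1-benzofuran (racemic trans, both enantiomers written) | Brc1ccc2c(c1)[C@H](c1cc(OCc3ccccc3)cc(OCc3ccccc3)c1)[C@@H](c1ccc(OCc3ccccc3)cc1)O2.Brc1ccc2c(c1)[C@@H](c1cc(OCc3ccccc3)cc(OCc3ccccc3)c1)[C@H](c1ccc(OCc3ccccc3)cc1)O2
F8 | step 14 | (1E,2R,3R)-2-(3,5-dihydroxyphenyl)-1-{[(2S,3S)-3-(3,5-dihydroxyphenyl)-2-(4-hydroxyphenyl)-2,3-dihydro-1-benzofuran-5-yl]methylidene}-3-(4-hydroxyphenyl)-2,3-dihydro-1H-indene-4,6-diol | Oc1ccc([C@@H]2c3c(O)cc(O)cc3/C(=C/c3ccc4c(c3)[C@H](c3cc(O)cc(O)c3)[C@@H](c3ccc(O)cc3)O4)[C@H]2c2cc(O)cc(O)c2)cc1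
A1 | alternative 1 | (1Z,2R,3R)-2-(3,5-dihydroxyphenyl)-3-(4-hydroxyphenyl)-1-[(4-hydroxyphenyl)methylidene]-2,3-dihydro-1H-indene-4,6-diol | Oc1ccc([C@@H]2c3c(O)cc(O)cc3/C(=C\c3ccc(O)cc3)[C@H]2c2cc(O)cc(O)c2)cc1
A2 | alternative 1 | 5-[(E)-2-(4-hydroxyphenyl)ethenyl]benzene-1,3-diol | Oc1ccc(/C=C/c2cc(O)cc(O)c2)cc1
A3 | alternative 1 | (1Z,2R,3R)-2-(3,5-dihydroxyphenyl)-1-{[(2R,3R)-3-(3,5-dihydroxyphenyl)-2-(4-hydroxyphenyl)-2,3-dihydro-1-benzofuran-5-yl]methylidene}-3-(4-hydroxyphenyl)-2,3-dihydro-1H-indene-4,6-diol | Oc1ccc([C@@H]2c3c(O)cc(O)cc3/C(=C\c3ccc4c(c3)[C@@H](c3cc(O)cc(O)c3)[C@H](c3ccc(O)cc3)O4)[C@H]2c2cc(O)cc(O)c2)cc1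
A4 | alternative 2 | (2R,3R)-4,6-bis(benzyloxy)-3-[4-(benzyloxy)phenyl]-2-[3,5-bis(benzyloxy)phenyl]-2,3-dihydro-1H-inden-1-one | c5ccccc5COc1ccc([C@@H]2c3c(OCc5ccccc5)cc(OCc5ccccc5)cc3C(=O)[C@H]2c2cc(OCc5ccccc5)cc(OCc5ccccc5)c2)cc1
A5 | alternative 2 | ({(2S,3S)-2-[4-(benzyloxy)phenyl]-3-[3,5-bis(benzyloxy)phenyl]-2,3-dihydro-1-benzofuran-5-yl}methyl)(triphenyl)phosphonium bromide | [Br-].c1ccc(cc1)[P+](Cc1ccc2c(c1)[C@H](c1cc(OCc3ccccc3)cc(OCc3ccccc3)c1)[C@@H](c1ccc(OCc3ccccc3)cc1)O2)(c1ccccc1)c1ccccc1
A6 | alternative 2 | (1E,2R,3R)-4,6-bis(benzyloxy)-3-[4-(benzyloxy)phenyl]-2-[3,5-bis(benzyloxy)phenyl]-1-({(2S,3S)-2-[4-(benzyloxy)phenyl]-3-[3,5-bis(benzyloxy)phenyl]-2,3-dihydro-1-benzofuran-5-yl}methylidene)-2,3-dihydro-1H-indene | c5ccccc5COc1ccc([C@@H]2c3c(OCc5ccccc5)cc(OCc5ccccc5)cc3/C(=C/c3ccc4c(c3)[C@H](c3cc(OCc5ccccc5)cc(OCc5ccccc5)c3)[C@@H](c3ccc(OCc5ccccc5)cc3)O4)[C@H]2c2cc(OCc5ccccc5)cc(OCc5ccccc5)c2)cc1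
A7 | alternative 3 | 1,5-bis(benzyloxy)-2-{(1R,2R)-1-[4-(benzyloxy)phenyl]-2-[3,5-bis(benzyloxy)phenyl]-4-{(2S,3S)-2-[4-(benzyloxy)phenyl]-3-[3,5-bis(benzyloxy)phenyl]-2,3-dihydro-1-benzofuran-5-yl}but-3-yn-1-yl}-3-bromobenzene | c5ccccc5COc1ccc([C@@H]([C@@H](C#Cc2ccc3c(c2)[C@H](c2cc(OCc5ccccc5)cc(OCc5ccccc5)c2)[C@@H](c2ccc(OCc5ccccc5)cc2)O3)c2cc(OCc5ccccc5)cc(OCc5ccccc5)c2)c2c(OCc5ccccc5)cc(OCc5ccccc5)cc2Br)cc1
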